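Ring A, the hexasubstituted phloroglucinol, is cut at C1–C2 and C5–C6. Atoms C2 to C5 alternate oxygen-bearing and arm-bearing carbons. This is the pattern left when two molecules of a monosubstituted ketene join head to tail. C6, C1 and the hexanoyl chain make up a 3-oxooctanoate. In one flask the keto ester enolate is acylated at C1 by a β-lactone carbonyl, and C5 then closes onto the ester, giving aromatic ring A with all six substituents. The precursor is the (Z)-4-alkylidene-oxetan-2-one built from two copies of one enantiopure ketene. Each copy carries the isopropyl-bearing stereocentre and a syncarpyl enol masked as its methyl ether.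

Key step: step 5

Remarks on the chemistry
- Ring A numbering: C1 carries the hexanoyl group, C2, C4 and C6 the hydroxy groups, and C3 and C5 the arms. "Arm" means CH(i-Pr)(syncarpyl).
- Both arm centres of 13 have the same sense, (R). The same spatial arrangement is called (S) in 3–6 only because a CH2 group ranks below isopropyl.
- The syncarpyl trione is symmetric, so methylation of either flanking oxygen gives the same compound.
- Assumption: syncarpic acid 1 is purchased.
- A 2-alkylidene derivative of a cyclic 1,3-dione holds its two carbonyl groups divergent and cannot chelate a chiral Lewis acid. The stereocentre is therefore set on an enal by iminium catalysis, with 1 as the nucleophile.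

Step 1
Reactants: 1 syncarpic acid (2,2,4,4-tetramethylcyclohexane-1,3,5-trione); 2 (E)-4-methylpent-2-enal
Product: 3 (4S)-2-hydroxy-4-isopropyl-6,6,8,8-tetramethyl-3,4-dihydro-2H-chromene-5,7(6H,8H)-dione (lactol as anomer mixture)
Conditions: (S)-2-[bis(3,5-bis(trifluoromethyl)phenyl)(trimethylsilyloxy)methyl]pyrrolidine (10 mol %), CH2Cl2, 0 °C → rt
Reagents that add atoms: none
Why: Iminium-catalysed Michael addition of a cyclic 1,3-dicarbonyl C–H acid to an enal with hemiacetal closure is established chemistry, and in the (E)-iminium ion the diaryl(silyloxy)methyl group of the (S)-catalyst covers one face, so that C6 of 1 adds to the open face of the β-carbon and sets the (S) centre from which both arm centres of 13 derive.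

Step 2
Reactants: 3 lactol
Product: 4 (3S)-3-(2-methoxy-3,3,5,5-tetramethyl-4,6-dioxocyclohex-1-en-1-yl)-4-methylpentanal
Conditions: Me3SiCHN2 (1.2 equiv), PhMe/MeOH 4:1, 0 °C
Reagents that add atoms: trimethylsilyldiazomethane, C[Si](C)(C)C=[N+]=[N-]
Why: O-Methylation of an acidic enol by a diazoalkane: only the ring-opened enol–aldehyde tautomer of 3 is acidic enough to protonate the reagent, so the lactol drains into 4 under neutral conditions that give retro-Michael racemisation no chance.

Step 3
Reactants: 4 aldehyde
Product: 5 (3S)-3-(2-methoxy-3,3,5,5-tetramethyl-4,6-dioxocyclohex-1-en-1-yl)-4-methylpentanoic acid (used without storage)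
Conditions: NaClO2, NaH2PO4, 2-methylbut-2-ene, t-BuOH/H2O, 0 °C → rt
Reagents that add atoms: sodium chlorite NaClO2, [Na+].[O-]Cl=O
Why: Pinnick oxidation takes the aldehyde to the acid in a weakly acidic buffer that touches neither the hindered vinylogous ester nor the neighbouring stereocentre, the alkene scavenger removing hypochlorous acid before it can chlorinate the enol ether.

Step 4
Reactants: 5 arm acid (two molecules)
Product: 8 (Z)-4-alkylidene-oxetan-2-one dimer of the arm ketene, via acid chloride 6 (not isolated), via arm ketene 7 (not isolated)
Conditions: 1-chloro-N,N,2-trimethylprop-1-en-1-amine (1.05 equiv), CH2Cl2, −10 °C; then Et3N (1.5 equiv), quinuclidine (10 mol %), PhMe, −10 °C → rt, about 0.5 M; filtration through a short silica plug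
Reagents that add atoms: none
Why: Amine-induced dehydrochlorination of an acid chloride and nucleophile-catalysed head-to-tail dimerisation of the resulting aldoketene to the (Z)-alkylidene β-lactone is the normal fate of monosubstituted ketenes, α-branched ones included; the chloroenamine makes 6 without HCl, the immediate amine treatment leaves the vinylogous ester oxygen little time to attack the acyl chloride, the arm centres lie outside the reacting atoms, and joining two copies of one enantioenriched unit diverts most of the minor enantiomer into a separable diastereomer.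

Step 5
Reactants: 8 ketene dimer; 9 methyl 3-oxooctanoate
Product: 12 myrtucommulone F bis(methyl enol ether), via sodium enolate 10 (not isolated), via acyclic triketo ester 11 (not isolated)
Conditions: 9 (1.1 equiv), NaH (1.1 equiv), THF, 0 °C; 8, −30 °C → rt; NaN(SiMe3)2 (3.2 equiv), −78 → 0 °C; AcOH quench; chromatography
Reagents that add atoms: none
Why: Proposed new method: enolate 10 adds through carbon to the strained lactone carbonyl C2 of 8, the acyl–oxygen bond breaks and the C4–C5 enolate set free is at once quenched by the very acidic C1–H, so that 11 rests as its sodium triacylmethanide (an O-acylated by-product is itself an acyl donor and drains to this sink). The second base charge, which the sequence cannot do without, re-forms the C4–C5 enolate (in equilibrium with the C3 enolate), C5 adds to the ester carbon C6, methoxide leaves and two enolisations aromatise ring A. The closest known reaction types are the C-acylation of 1,3-dicarbonyl enolates by diketene and the base-induced Claisen cyclisation of polyketo esters to acylphloroglucinols; running both in one flask on a dimer that carries a bulky group at C3 and at C5 is without precedent. Ring A closes in the 6-(enolendo)-exo-trig mode and no stereocentre is formed, since C1, C3 and C5 all end as sp2 carbons. The step needs Claisen closure rather than aldol closure at the hexanoyl carbonyl or closure through oxygen: on the crowded anionic C1 the charge rests mainly on the two ketone oxygens while the ester is twisted out of conjugation and stays the best electrophile, an aldolate cannot lose oxide in the aprotic basic medium and reverts, a 2-pyranone can be reopened by the methoxide released, and only the Claisen path ends in an irreversible deprotonation to the phloroglucinolate. The arm centres survive because an O-methylated syncarpyl carbon cannot depart as an enolate, which closes the retro-Michael channel from the C3 and C5 enolates, and because methoxide can exchange with the methyl enol ethers only degenerately.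

Step 6
Reactants: 12 bis(methyl enol ether)
Product: 13 myrtucommulone F
Conditions: NaSEt (8 equiv), DMF, 0 °C → rt; AcOH/NaOAc buffer (pH 5)
Reagents that add atoms: none
Why: Thiolate SN2 O-demethylation: each vinylogous ester oxygen leaves as a β-triketone enolate about as stabilised as a carboxylate, the methyl carbon is open whereas the ring carbon is shielded by a quaternary neighbour, and room temperature without acid avoids both cyclodehydration of enol and phenol to a pyran ring and reversible cleavage of the arm C–C bonds.

Compound list
1 | syncarpic acid (2,2,4,4-tetramethylcyclohexane-1,3,5-trione) | CC1(C)C(=O)CC(=O)C(C)(C)C1=O | starting material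
2 | (E)-4-methylpent-2-enal | CC(C)/C=C/C=O | starting material
3 | (4S)-2-hydroxy-4-isopropyl-6,6,8,8-tetramethyl-3,4-dihydro-2H-chromene-5,7(6H,8H)-dione, anomer mixture | OC1C[C@@H](C(C)C)C2=C(O1)C(C)(C)C(=O)C(C)(C)C2=O | intermediate
4 | (3S)-3-(2-methoxy-3,3,5,5-tetramethyl-4,6-dioxocyclohex-1-en-1-yl)-4-methylpentanal | O=CC[C@H](C1=C(OC)C(C)(C)C(=O)C(C)(C)C1=O)C(C)C | intermediate
5 | (3S)-3-(2-methoxy-3,3,5,5-tetramethyl-4,6-dioxocyclohex-1-en-1-yl)-4-methylpentanoic acid | OC(=O)C[C@H](C1=C(OC)C(C)(C)C(=O)C(C)(C)C1=O)C(C)C | intermediate
6 | (3S)-3-(2-methoxy-3,3,5,5-tetramethyl-4,6-dioxocyclohex-1-en-1-yl)-4-methylpentanoyl chloride | ClC(=O)C[C@H](C1=C(OC)C(C)(C)C(=O)C(C)(C)C1=O)C(C)C | intermediate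
7 | arm ketene, (3R)-3-(2-methoxy-3,3,5,5-tetramethyl-4,6-dioxocyclohex-1-en-1-yl)-4-methylpent-1-en-1-one | O=C=C[C@H](C1=C(OC)C(C)(C)C(=O)C(C)(C)C1=O)C(C)C | intermediate
8 | (4Z)-oxetan-2-one carrying the (R)-arm at C3 and the (R)-arm-methylidene group at C4, epimers at C3 | O=C1O/C(=C\[C@H](C2=C(OC)C(C)(C)C(=O)C(C)(C)C2=O)C(C)C)C1[C@H](C1=C(OC)C(C)(C)C(=O)C(C)(C)C1=O)C(C)C | intermediate
9 | methyl 3-oxooctanoate | CCCCCC(=O)CC(=O)OC | starting material
10 | sodium enolate of methyl 3-oxooctanoate | CCCCCC([O-])=CC(=O)OC.[Na+] | intermediate
11 | methyl 2-hexanoyl-3,5-dioxohexanoate carrying an O-methylated arm at C4 and at C6 (ring A atoms C3 and C5), arm centres as in 8, drawn as the neutral keto form | CCCCCC(=O)C(C(=O)OC)C(=O)C([C@H](C1=C(OC)C(C)(C)C(=O)C(C)(C)C1=O)C(C)C)C(=O)C[C@H](C1=C(OC)C(C)(C)C(=O)C(C)(C)C1=O)C(C)C | intermediate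
12 | myrtucommulone F bis(methyl enol ether), both arm centres (R) | CCCCCC(=O)c1c(O)c([C@H](C2=C(OC)C(C)(C)C(=O)C(C)(C)C2=O)C(C)C)c(O)c([C@H](C2=C(OC)C(C)(C)C(=O)C(C)(C)C2=O)C(C)C)c1O | intermediate
13 | myrtucommulone F, both arm centres (R) | CCCCCC(=O)c1c(O)c([C@H](C2=C(O)C(C)(C)C(=O)C(C)(C)C2=O)C(C)C)c(O)c([C@H](C2=C(O)C(C)(C)C(=O)C(C)(C)C2=O)C(C)C)c1O | target

Total step count: 6
Longest linear sequence: 6 steps (1 → 3 → 4 → 5 → 8 → 12 → 13)

Steps most likely to fail

Step 5 (the step labelled as a proposed new method).
- **What may go wrong:**
  - After the acylation the chain may stay parked as an unreactive polyanion, because the hindered C5 cannot reach the ester.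
  - Closure through the C4 oxygen may take over.
  - Deprotonation in the hexanoyl chain, followed by aldol closure, may take over.
  - Cleavage of the triacylmethane by alkoxide may take over.
- **Fallback:** it uses known chemistry only, sets out from 8 and comes back at 12. The same two ring bonds are made in the opposite order.
  - Methanolysis of 8 (MeOH, cat. DMAP, CH2Cl2, rt), the standard opening of ketene dimers by alcohols, should give the methyl β-keto ester F1.
  - Its dianion (NaH, then LiN(iPr)2, THF, −78 °C) is acylated at the γ-carbon C5 by the ester group of enolate 10. This is the γ-acylation of β-keto ester dianions, and it should give the linear methyl 3,5,7-trioxododecanoate F2.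
  - NaOMe in MeOH then closes the doubly activated C1 methylene onto the ester carbon C2, the classical Claisen cyclisation of a 3,5,7-triketo ester.
  - The rival aldol closure from C3 would create a quaternary carbon, cannot aromatise and reverts. The product is 12.

Step 4.
- **What may go wrong:**
  - The vinylogous ester carbonyl oxygen may attack the acyl chloride or the ketene as a neighbouring group. Transfer of the O-methyl group to chloride and six-membered lactonisation would follow, and this may outrun the bimolecular dimerisation.
  - The branched arm slows the dimerisation further.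
  - Oligomerisation of the ketene is a second drain.
- **Fallback:** it sets out from 4 and 5 and comes back at 12. It uses neither an acyl halide nor a ketene, and it gives up the one-flask annulation while keeping the same ring bonds.
  - Acid 5 is esterified (Me3SiCHN2, PhMe/MeOH) to the methyl ester F3.
  - The lithium enolate of F3 (LiN(iPr)2, THF, −78 °C) adds to aldehyde 4 in an aldol addition. This should give the β-hydroxy ester F4 as a diastereomer mixture whose new centres are erased later.
  - Dess–Martin periodinane oxidises F4 to the β-keto ester F1. F1 is carried through the trioxo ester F2 to 12 as described under step 5.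

Step 6.
- **What may go wrong:**
  - Dealkylation may stall as negative charge builds up on the phenolate.
  - Thiolate may add at the ring carbon of the vinylogous ester.
  - In the basic medium the unmasked arms may cleave and re-add reversibly, with loss of configuration.
- **Fallback:** it sets out from 12 and comes back at 13. The anionic dealkylation is replaced by an electrophile-assisted one on a temporarily silylated, base-free substrate.
  - N,O-bis(trimethylsilyl)acetamide (CH2Cl2, rt) should give the tris(trimethylsilyl) ether F5, so that no acidic proton is left.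
  - Me3SiI (2.5 equiv, CH2Cl2, −20 → 0 °C) silylates each vinylogous ester carbonyl oxygen. Iodide removes the methyl group, giving the pentakis(trimethylsilyl) derivative F6.
  - Stirring F6 in MeOH at rt strips all silyl groups and gives 13.

Further compounds
F1 | step 5 | methyl 3-oxobutanoate carrying an O-methylated arm at C2 and at C4 (methanol adduct of 8), arm centres as in 8 | COC(=O)C([C@H](C1=C(OC)C(C)(C)C(=O)C(C)(C)C1=O)C(C)C)C(=O)C[C@H](C1=C(OC)C(C)(C)C(=O)C(C)(C)C1=O)C(C)C
F2 | step 5 | methyl 3,5,7-trioxododecanoate carrying an O-methylated arm at C2 and at C4, arm centres as in 8 | COC(=O)C([C@H](C1=C(OC)C(C)(C)C(=O)C(C)(C)C1=O)C(C)C)C(=O)C([C@H](C1=C(OC)C(C)(C)C(=O)C(C)(C)C1=O)C(C)C)C(=O)CC(=O)CCCCC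
F3 | step 4 | methyl (3S)-3-(2-methoxy-3,3,5,5-tetramethyl-4,6-dioxocyclohex-1-en-1-yl)-4-methylpentanoate | COC(=O)C[C@H](C1=C(OC)C(C)(C)C(=O)C(C)(C)C1=O)C(C)C
F4 | step 4 | methyl 3-hydroxybutanoate carrying an O-methylated arm at C2 and at C4, mixture at C2 and C3 | COC(=O)C([C@H](C1=C(OC)C(C)(C)C(=O)C(C)(C)C1=O)C(C)C)C(O)C[C@H](C1=C(OC)C(C)(C)C(=O)C(C)(C)C1=O)C(C)C
F5 | step 6 | tris(trimethylsilyl) ether of 12 | CCCCCC(=O)c1c(O[Si](C)(C)C)c([C@H](C2=C(OC)C(C)(C)C(=O)C(C)(C)C2=O)C(C)C)c(O[Si](C)(C)C)c([C@H](C2=C(OC)C(C)(C)C(=O)C(C)(C)C2=O)C(C)C)c1O[Si](C)(C)C
F6 | step 6 | pentakis(trimethylsilyl) derivative of 13 | CCCCCC(=O)c1c(O[Si](C)(C)C)c([C@H](C2=C(O[Si](C)(C)C)C(C)(C)C(=O)C(C)(C)C2=O)C(C)C)c(O[Si](C)(C)C)c([C@H](C2=C(O[Si](C)(C)C)C(C)(C)C(=O)C(C)(C)C2=O)C(C)C)c1O[Si](C)(C)C
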